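**Retrosynthetic overview**

1. Feature: in the six-membered ring, the quaternary carbon C7 (benzofuran numbering) carries both the isobutyryl and a prenyl group and stands para to the C4 carbonyl oxygen, which is flanked by the methyl-bearing C5 and the ring-fusion carbon C3a that holds the furan CH2. A prenyl group parked on that oxygen of the flat arene can therefore reach C7 by two consecutive [3,3] shifts across either blocked neighbour.
2. Last bond: C5–prenyl, by palladium-catalysed allylation of the 2-methyl-1,3-dione enol that the dearomatisation leaves. Before it: C7–prenyl, by a dearomative Claisen–Cope shift of the C4 prenyl ether, run on the transiently O-silylated arene.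
3. The dihydrofuran comes from 5-exo opening of an enantioenriched epoxide by the phenol next to the acyl-bearing carbon. The ArCH2–epoxide bond comes from reductive alkylation of the single free ring CH with the epoxy aldehyde of Sharpless-epoxidised nerol.
4. The arene is 2-methylphloroglucinol, C-acylated and then O-prenylated at the hydroxyl para to the ketone.
5. Ring order: carbocycle bought as a benzene ring; dihydrofuran closed; carbocycle dearomatised (key step) and then fully quaternised. No further ring is formed.

Key step: step 7

Remark on the chemistry: the target is read from its SMILES as the (2S,5S,7S) compound with an (S)-carbinol; the two ring prenyl groups are trans, and the furan side chain lies on the ring face of the isobutyryl group.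

**Step 1**
Reactants: 1 2,4,6-trihydroxytoluene + 2 isobutyryl chloride
Product: 3 1-(2,4,6-trihydroxy-3-methylphenyl)-2-methylpropan-1-one (3-methylphlorisobutyrophenone)
Conditions: AlCl3 (4 equiv), PhNO2, 65 °C
Reagents that add atoms: none
Why: Friedel–Crafts C-acylation; the two free ring positions of the triol are equivalent and the first acyl group deactivates the ring against a second acylation.

**Step 2**
Reactants: 3 1-(2,4,6-trihydroxy-3-methylphenyl)-2-methylpropan-1-one + 4 prenol
Product: 5 1-[2,6-dihydroxy-3-methyl-4-(3-methylbut-2-enyloxy)phenyl]-2-methylpropan-1-one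
Conditions: PPh3, DIAD, THF, 0 °C to rt
Reagents that add atoms: none
Why: Mitsunobu etherification; the hydroxyl para to the ketone is the most acidic and the only one neither chelated to nor crowded by the carbonyl group, so it displaces the primary allylic oxyphosphonium ion by SN2 without C-alkylation.

**Step 3**
Reactants: 6 nerol
Product: 7 (2R,3S)-2,3-epoxynerol
Conditions: Ti(OiPr)4 (cat.), D-(−)-diethyl tartrate (cat.), t-BuOOH, 4 Å MS, CH2Cl2, −20 °C
Reagents that add atoms: tert-butyl hydroperoxide CC(C)(C)OO
Why: Sharpless asymmetric epoxidation; with the D-tartrate the oxygen is delivered to the face of the Z-allylic alcohol that gives the 2R,3S epoxide, fixing both carbons that become the furan CH and the tertiary carbinol, while the remote alkene (not an allylic alcohol) is left alone.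

**Step 4**
Reactants: 7 (2R,3S)-2,3-epoxynerol
Product: 8 (2S,3S)-3-methyl-3-(4-methylpent-3-enyl)oxirane-2-carbaldehyde (cis-2,3-epoxyneral)
Conditions: SO3·pyridine, DMSO, i-Pr2NEt, CH2Cl2, 0 °C; used crude
Reagents that add atoms: none
Why: Parikh–Doering oxidation; activated DMSO oxidises the primary alcohol under buffered non-acidic conditions that leave the epoxide and both stereocentres untouched (the 2S label reflects a priority change only).

**Step 5**
Reactants: 5 1-[2,6-dihydroxy-3-methyl-4-(3-methylbut-2-enyloxy)phenyl]-2-methylpropan-1-one + 8 (2S,3S)-3-methyl-3-(4-methylpent-3-enyl)oxirane-2-carbaldehyde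
Product: 10 1-[2,6-dihydroxy-3-methyl-5-{[(2R,3S)-3-methyl-3-(4-methylpent-3-enyl)oxiran-2-yl]methyl}-4-(3-methylbut-2-enyloxy)phenyl]-2-methylpropan-1-one, via ortho-quinone methide 9 (not isolated)
Conditions: L-proline (20 mol%), Hantzsch ester (1.2 equiv), CH2Cl2, 0 °C to rt
Reagents that add atoms: none
Why: Organocatalytic reductive alkylation (Knoevenagel-type condensation, then Hantzsch ester transfer hydrogenation); the one unsubstituted, triply oxygen-activated ring carbon adds to the proline iminium ion of the aldehyde, loss of the amine gives quinone methide 9, and hydride transfer to its exocyclic carbon restores the arene, while the epoxide carbons are spared because this aldehyde cannot form an enamine without placing a double bond on the oxirane.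

**Step 6**
Reactants: 10 the C-(2,3-epoxyneryl) arene
Product: 11 1-{(2S)-6-hydroxy-2-[(2S)-2-hydroxy-6-methylhept-5-en-2-yl]-5-methyl-4-(3-methylbut-2-enyloxy)-2,3-dihydro-1-benzofuran-7-yl}-2-methylpropan-1-one
Conditions: K2CO3, MeOH, rt
Reagents that add atoms: none
Why: Intramolecular 5-exo-tet epoxide opening; the phenoxide ortho to the new CH2 attacks the nearer secondary epoxide carbon with inversion to give the (S)-furan CH and frees the (S)-tertiary carbinol unchanged, and because the other flanking oxygen is the prenyl ether only this oxygen can close.

**Step 7**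
Reactants: 11 the 4-prenyloxy-6-hydroxy-5-methyl-7-isobutyryl-2,3-dihydrobenzofuran
Product: 16 (2S,7S)-6-hydroxy-2-[(2S)-2-hydroxy-6-methylhept-5-en-2-yl]-5-methyl-7-(3-methylbut-2-enyl)-7-(2-methylpropanoyl)-3,7-dihydro-1-benzofuran-4(2H)-one, via bis-TMS ether 12 (not isolated), via methyl-carbon ortho-dienone 13 (not isolated), via ring-fusion ortho-dienone 14 (not isolated), via bis-TMS para-dienone 15 (not isolated)
Conditions: BSA (5 equiv), 1,2-dichlorobenzene, 80 °C then 170 °C (sealed, argon); then 10% aq. citric acid, THF/MeOH, rt
Reagents that add atoms: none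
Why: Proposed new method: BSA first caps the chelated phenol and the tertiary alcohol as TMS ethers (12), which removes the hydrogen bond and coplanarity that stabilise the acyl arene and leaves no mobile proton that could relay the allyl unit elsewhere; on heating, the aryl prenyl ether shifts by a Claisen [3,3] step to either blocked ortho carbon (methyl-bearing in 13, ring-fusion in 14), and since neither 1,1-dimethylallyl dienone can enolise, a Cope [3,3] step carries the group on to the para, acyl-bearing carbon as a linear prenyl group (15), after which mild acid removes both silyl groups. The closest known reaction type is the aromatic para-Claisen (Claisen–Cope) rearrangement of 2,6-disubstituted aryl prenyl ethers, together with dearomatising Claisen shifts of phloroglucinol allyl ethers; new here is that the para carbon carries an acyl group, so the sequence must rest at the cyclohexadienone, which is expected to be downhill because the crowded 1,1-dimethylallyl dienones relax to a linear prenyl group and the product is a doubly oxygen-stabilised cross-conjugated dienone of a phloroglucinol-type ring with little aromatic stabilisation to lose. No ring closes: the O–CH2 bond of the ether breaks and a C–CH2 bond forms at the acyl-bearing carbon, turning the benzene ring into the cyclohexadienone of the target. The new quaternary stereocentre is controlled by the silyloxyalkyl side chain on the furan CH: both shifts are suprafacial, so the prenyl group stays on one ring face and is expected to choose the face anti to that side chain, most decisively when it passes the adjacent ring-fusion carbon. The step needs regioselectivity, secured by the two blocked ortho carbons and the silylated phenol so that only the para carbon can be reached, and facial selectivity, which is expected to be modest, so the C7 epimer would be removed by chromatography.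

**Step 8**
Reactants: 4 prenol
Product: 17 tert-butyl 3-methylbut-2-enyl carbonate
Conditions: Boc2O, DMAP (10 mol%), MeCN, rt
Reagents that add atoms: di-tert-butyl dicarbonate CC(C)(C)OC(=O)OC(=O)OC(C)(C)C
Why: Carbonate formation from a primary alcohol and Boc2O under nucleophilic catalysis; it gives an ionisable prenyl donor that releases its own base on ionisation.

**Step 9**
Reactants: 16 the dearomatised dienone + 17 tert-butyl 3-methylbut-2-enyl carbonate
Product: 18 (2S,5S,7S)-2-[(2S)-2-hydroxy-6-methylhept-5-en-2-yl]-5-methyl-5,7-bis(3-methylbut-2-enyl)-7-(2-methylpropanoyl)-2,3-dihydro-1-benzofuran-4,6(5H,7H)-dione (CNP0250451.1)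
Conditions: Pd2(dba)3·CHCl3 (2.5 mol%), DACH-phenyl Trost ligand (antipode matched to the substrate, 7.5 mol%), THF, 0 °C to rt
Reagents that add atoms: none
Why: Tsuji–Trost allylation; zerovalent palladium ionises the carbonate, the released tert-butoxide deprotonates the vinylogous acid, and the soft 2-methyl-1,3-dione enolate attacks the unsubstituted terminus of the π-prenyl complex at carbon (any O-prenyl enol ether re-ionises), creating the methyl-bearing quaternary centre on the face selected by the matched chiral ligand and, to a smaller extent, by the ring prenyl group screening its own face, so the new prenyl group should enter trans to it.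

**Compound list**

1 | 2,4,6-trihydroxytoluene (2-methylphloroglucinol) | Cc1c(O)cc(O)cc1O | starting material
2 | isobutyryl chloride | CC(C)C(Cl)=O | starting material
3 | 1-(2,4,6-trihydroxy-3-methylphenyl)-2-methylpropan-1-one | CC(C)C(=O)c1c(O)cc(O)c(C)c1O | intermediate
4 | prenol (3-methylbut-2-en-1-ol) | CC(C)=CCO | starting material
5 | 1-[2,6-dihydroxy-3-methyl-4-(3-methylbut-2-enyloxy)phenyl]-2-methylpropan-1-one | CC(C)C(=O)c1c(O)cc(OCC=C(C)C)c(C)c1O | intermediate
6 | nerol ((2Z)-3,7-dimethylocta-2,6-dien-1-ol) | CC(C)=CCC/C(C)=C\CO | starting material
7 | (2R,3S)-2,3-epoxynerol | CC(C)=CCC[C@]1(C)O[C@@H]1CO | intermediate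
8 | (2S,3S)-3-methyl-3-(4-methylpent-3-enyl)oxirane-2-carbaldehyde | CC(C)=CCC[C@]1(C)O[C@@H]1C=O | intermediate
9 | ortho-quinone methide from 5 and 8 (formed in the flask, not isolated; exocyclic alkene geometry not defined) | CC(C)=CCC[C@]1(C)O[C@@H]1C=C2C(=O)C(C(=O)C(C)C)=C(O)C(C)=C2OCC=C(C)C | intermediate
10 | C-(2,3-epoxyneryl) arene, (2R,3S)-epoxide | CC(C)=CCC[C@]1(C)O[C@@H]1Cc1c(O)c(C(=O)C(C)C)c(O)c(C)c1OCC=C(C)C | intermediate
11 | 1-{(2S)-6-hydroxy-2-[(2S)-2-hydroxy-6-methylhept-5-en-2-yl]-5-methyl-4-(3-methylbut-2-enyloxy)-2,3-dihydro-1-benzofuran-7-yl}-2-methylpropan-1-one | CC(C)=CCC[C@](C)(O)[C@@H]1Cc2c(O1)c(C(=O)C(C)C)c(O)c(C)c2OCC=C(C)C | intermediate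
12 | bis(trimethylsilyl) ether of 11 at the C6 phenol and the tertiary alcohol (not isolated) | CC(C)=CCC[C@](C)(O[Si](C)(C)C)[C@@H]1Cc2c(O1)c(C(=O)C(C)C)c(O[Si](C)(C)C)c(C)c2OCC=C(C)C | intermediate
13 | ortho-dienone with the 1,1-dimethylallyl group on the methyl-bearing carbon C5, anti to the furan side chain (not isolated) | CC(C)=CCC[C@](C)(O[Si](C)(C)C)[C@@H]1CC2=C(O1)C(C(=O)C(C)C)=C(O[Si](C)(C)C)[C@](C)(C(C)(C)C=C)C2=O | intermediate
14 | ortho-dienone with the 1,1-dimethylallyl group on the ring-fusion carbon C3a, anti to the furan side chain (not isolated) | CC(C)=CCC[C@](C)(O[Si](C)(C)C)[C@@H]1C[C@@]2(C(C)(C)C=C)C(O1)=C(C(=O)C(C)C)C(O[Si](C)(C)C)=C(C)C2=O | intermediate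
15 | bis(trimethylsilyl) ether of 16: para-dienone with prenyl and isobutyryl on C7 (not isolated) | CC(C)=CCC[C@](C)(O[Si](C)(C)C)[C@@H]1CC2=C(O1)[C@@](CC=C(C)C)(C(=O)C(C)C)C(O[Si](C)(C)C)=C(C)C2=O | intermediate
16 | (2S,7S)-6-hydroxy-2-[(2S)-2-hydroxy-6-methylhept-5-en-2-yl]-5-methyl-7-(3-methylbut-2-enyl)-7-(2-methylpropanoyl)-3,7-dihydro-1-benzofuran-4(2H)-one | CC(C)=CCC[C@](C)(O)[C@@H]1CC2=C(O1)[C@@](CC=C(C)C)(C(=O)C(C)C)C(O)=C(C)C2=O | intermediate
17 | tert-butyl 3-methylbut-2-enyl carbonate | CC(C)=CCOC(=O)OC(C)(C)C | intermediate
18 | CNP0250451.1, (2S,5S,7S)-2-[(2S)-2-hydroxy-6-methylhept-5-en-2-yl]-5-methyl-5,7-bis(3-methylbut-2-enyl)-7-(2-methylpropanoyl)-2,3-dihydro-1-benzofuran-4,6(5H,7H)-dione | CC(C)=CCC[C@](C)(O)[C@@H]1CC2=C(O1)[C@@](CC=C(C)C)(C(=O)C(C)C)C(=O)[C@@](C)(CC=C(C)C)C2=O | target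

**Totals**

Total step count: 9. Longest linear sequence: 6 steps (1, 2, 5, 6, 7, 9 from 2-methylphloroglucinol, or 3, 4, 5, 6, 7, 9 from nerol).

**Steps most likely to fail**

Step 7 (Proposed new method). Three things may go wrong:
- The equilibrium between the silylated aryl ether, the two ortho-dienones and the para-dienone may not lie far enough on the dearomatised side.
- The 1,1-dimethylallyl dienones may lose the allyl unit by heterolysis at the temperature needed.
- The prenyl group may show little preference for the face anti to the furan side chain.

Unchanged ether would be recovered after desilylation and resubjected. The fallback uses known reactions and sets out from 11: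
- Treatment with Pd(PPh3)4, or with the zerovalent palladium/chiral ligand system of step 9, ionises the aryl prenyl ether. The π-prenyl unit is then expected to return to the methyl-bearing carbon, the site that intermolecular allylation of such phenoxides prefers, giving the dearomatised gem-methyl/prenyl β-triketone enol F1.
- O-Allylation of its acyl-conjugated enol (allyl bromide, K2CO3, acetone) gives the allyl enol ether F2.
- An aliphatic Claisen rearrangement (toluene, 110 °C) moves the allyl group to the adjacent acyl-bearing carbon, anti to the neighbouring ring prenyl group, giving the C7-allyl trione F3.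
- Cross-metathesis with 2-methyl-2-butene (second-generation Grubbs catalyst, CH2Cl2, 40 °C) turns the allyl into the prenyl group; the other trisubstituted alkenes only exchange degenerately. This rejoins the route at 18.

Step 5. The quinone methide may be intercepted by a second molecule of arene before hydride transfer, or the epoxide may be opened by the amine or by the acidic phenol (premature or 6-endo closure). The fallback sets out from 5:
- C-Alkylation of the phenoxide at the free ring carbon with neryl bromide (DBU, THF) gives the C-neryl arene F4.
- Phenol-directed epoxidation of the proximal alkene (VO(acac)2, t-BuOOH, CH2Cl2) with spontaneous 5-exo closure gives racemic 11. The relative configuration is correct because syn epoxidation of the Z-alkene is followed by anti opening.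
- Separation on a chiral stationary phase removes the enantiomer F5, and 11 rejoins the route at step 7.

Step 9. Facial discrimination at the nearly flat enolate may be poor, or O-prenylation and branched attack may compete. The fallback sets out from 16:
- O-Allylation (allyl bromide, K2CO3, acetone) gives the allyl enol ether F6.
- A thermal Claisen rearrangement (toluene, 110 °C) delivers the allyl group intramolecularly through a chair transition state to the methyl-bearing carbon, anti to the ring prenyl group, giving the C5-allyl trione F7.
- Cross-metathesis with 2-methyl-2-butene (second-generation Grubbs catalyst) converts the allyl into the prenyl group and rejoins the route at 18.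

**Further compounds**

F1 | step 7 | dearomatised enol with methyl and prenyl on C5 and the isobutyryl-conjugated C6 enol (prenyl syn to the furan side chain face as in the target) | CC(C)=CCC[C@](C)(O)[C@@H]1CC2=C(O1)C(C(=O)C(C)C)=C(O)[C@@](C)(CC=C(C)C)C2=O
F2 | step 7 | O6-allyl enol ether of F1 | CC(C)=CCC[C@](C)(O)[C@@H]1CC2=C(O1)C(C(=O)C(C)C)=C(OCC=C)[C@@](C)(CC=C(C)C)C2=O
F3 | step 7 | C7-allyl analogue of the target (allyl in place of the C7 prenyl group) | CC(C)=CCC[C@](C)(O)[C@@H]1CC2=C(O1)[C@@](CC=C)(C(=O)C(C)C)C(=O)[C@@](C)(CC=C(C)C)C2=O
F4 | step 5 | C-neryl arene, 1-[2,6-dihydroxy-3-methyl-5-((2Z)-3,7-dimethylocta-2,6-dienyl)-4-(3-methylbut-2-enyloxy)phenyl]-2-methylpropan-1-one | CC(C)=CCC/C(C)=C\Cc1c(O)c(C(=O)C(C)C)c(O)c(C)c1OCC=C(C)C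
F5 | step 5 | enantiomer of 11, (2R)-furan CH and (R)-carbinol | CC(C)=CCC[C@@](C)(O)[C@H]1Cc2c(O1)c(C(=O)C(C)C)c(O)c(C)c2OCC=C(C)C
F6 | step 9 | O6-allyl enol ether of 16 | CC(C)=CCC[C@](C)(O)[C@@H]1CC2=C(O1)[C@@](CC=C(C)C)(C(=O)C(C)C)C(OCC=C)=C(C)C2=O
F7 | step 9 | C5-allyl analogue of the target (allyl in place of the C5 prenyl group) | CC(C)=CCC[C@](C)(O)[C@@H]1CC2=C(O1)[C@@](CC=C(C)C)(C(=O)C(C)C)C(=O)[C@@](C)(CC=C)C2=O
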